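**Plan**

1. Ring numbering: oxolane O1, C2 (CH bearing 3,4-dimethoxyphenyl), C3 (Me), C4 (Me), C5 (CH bearing 4-hydroxy-3,5-dimethoxyphenyl). Retrosynthetic cuts in order: phenol O–Si; ring bond C2–C3 together with one C–H of the C3 methyl; O1–C2; C4–C5.
2. Forward: asymmetric anti-crotylation of silyl-protected syringaldehyde joins C5–C4–C3 with a vinyl terminus; C2 is hung on O1 as an O,S-acetal; the oxolane, the only ring made, closes last in one 5-exo radical event.
3. Enabling feature: C2 is both benzylic and alpha to O1, so it holds a radical. The tether O1–C5–C4 places it 5-exo to a vinyl group whose inner carbon is C3 and whose terminal carbon becomes the C3 methyl. The phenylthio group is the only helper and leaves in the ring-closing step.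
4. Stereochemistry: C5 (S) and C4 (S) are set by a chiral phosphoric acid catalyst in the crotylation; C3 (S) and C2 (R) are relayed from them in the cyclisation through a chair-like transition state with all substituents pseudo-equatorial.

Key step: step 5

Remark on the chemistry: the (S)-configured phosphoric acid is assumed to direct the crotyl group to the Si face of aldehyde 2, giving the (1S,2S) alcohol. If the sense proves opposite, the (R)-acid is used and nothing else changes.

**Route**

Step 1
Reactants: 1 syringaldehyde (4-hydroxy-3,5-dimethoxybenzaldehyde)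
Product: 2 3,5-dimethoxy-4-[(triisopropylsilyl)oxy]benzaldehyde
Conditions: TIPSCl, imidazole, DMF, rt to 40 °C
Reagents that add atoms: triisopropylsilyl chloride, CC(C)[Si](Cl)(C(C)C)C(C)C
Why: Silylation of the phenol; the bulky aryl silyl ether should survive the mild acid catalyst, NaH and the radical step, and fluoride removes it at the end without touching the benzylic C–O bonds.

Step 2
Reactants: 2 3,5-dimethoxy-4-[(triisopropylsilyl)oxy]benzaldehyde; 3 (E)-crotylboronic acid pinacol ester
Product: 5 (1S,2S)-1-{3,5-dimethoxy-4-[(triisopropylsilyl)oxy]phenyl}-2-methylbut-3-en-1-ol, via pinacol borate ester 4 (not isolated)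
Conditions: (S)-TRIP phosphoric acid (5 mol%), PhMe, −30 °C; aqueous work-up
Reagents that add atoms: none
Why: Chiral Brønsted acid-catalysed crotylboration of an aromatic aldehyde; the closed six-membered chair transition state turns the (E)-geometry of 3 into the anti relationship of C4 and C5, and the catalyst bound to the boronate selects the Si face of the aldehyde, setting C5 (S) and C4 (S); borate 4 is hydrolysed on work-up.

Step 3
Reactants: 6 (3,4-dimethoxyphenyl)methanol
Product: 7 3,4-dimethoxybenzyl phenyl sulfide
Conditions: PhSH (1.5 equiv), ZnI2 (10 mol%), ClCH2CH2Cl, rt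
Reagents that add atoms: thiophenol, Sc1ccccc1
Why: Lewis acid-catalysed dehydrative thioetherification of an electron-rich benzylic alcohol; the excess thiol should capture the benzylic cation before it alkylates another arene.

Step 4
Reactants: 7 3,4-dimethoxybenzyl phenyl sulfide; 5 (1S,2S)-1-{3,5-dimethoxy-4-[(triisopropylsilyl)oxy]phenyl}-2-methylbut-3-en-1-ol
Product: 10 (3,4-dimethoxyphenyl)(phenylsulfanyl)methyl (1S,2S)-1-{3,5-dimethoxy-4-[(triisopropylsilyl)oxy]phenyl}-2-methylbut-3-en-1-yl ether (O,S-acetal; both epimers at the acetal carbon), via alpha-chloro sulfide 8 (not isolated), via sodium alkoxide 9 (not isolated)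
Conditions: NCS, PhH, rt, then filtration (7 to 8); NaH, THF, 0 °C (5 to 9); solutions combined, 0 °C to rt
Reagents that add atoms: none
Why: Chlorination alpha to sulfur (chlorosulfonium salt, then Pummerer-type shift) gives 8, whose chloride is displaced by alkoxide 9 through the sulfur- and aryl-stabilised thionium ion pair (Williamson-type O-alkylation, as for methylthiomethyl ethers); no stereocentre of 5 is touched, and the new acetal centre is erased in step 5.

Step 5
Reactants: 10 O,S-acetal (both epimers)
Product: 11 (2R,3S,4S,5S)-2-(3,4-dimethoxyphenyl)-5-{3,5-dimethoxy-4-[(triisopropylsilyl)oxy]phenyl}-3,4-dimethyloxolane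
Conditions: Bu3SnH (1.3 equiv, syringe pump), Et3B (0.2 equiv), air, PhMe (0.01 M), 0 °C to rt
Reagents that add atoms: none
Why: Bu3Sn• removes the phenylthio group of 10 and leaves a C2 radical that is benzylic and stabilised by O1; held by the O1–C5–C4 tether, it adds to the internal vinyl carbon (C3), and the primary radical left on the terminal carbon takes hydrogen from Bu3SnH to become the C3 methyl group and to carry the chain. The closest known reaction type is the tin hydride-mediated cyclisation of 2-oxahex-5-enyl radicals, generated from O,S- or O,Se-acetals of homoallylic alcohols, to 3-methyloxolanes. The oxolane closes in the 5-exo-trig mode. C3 is controlled by the chair-like transition state in which the C5 aryl and C4 methyl groups set in step 2 are pseudo-equatorial, so the incipient CH2 lies trans to the C4 methyl and cis to the C5 aryl group; C2 is controlled in the same transition state by the 3,4-dimethoxyphenyl group taking the pseudo-equatorial site on the radical carbon, away from the axial C5–H, which gives the 2,3-cis and 2,5-cis relationships. The step needs ring closure to outrun direct reduction of the stabilised radical, beta-scission of its C5–O1 bond and 6-endo attack: slow addition of Bu3SnH at high dilution, the low temperature allowed by Et3B/air initiation, and the monosubstituted alkene secure these in turn. Both epimers of 10 give the same planar radical, so the acetal configuration does not matter.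

Step 6
Reactants: 11 silyl-protected oxolane
Product: 12 4-[(2S,3S,4S,5R)-5-(3,4-dimethoxyphenyl)-3,4-dimethyloxolan-2-yl]-2,6-dimethoxyphenol (CNP0326872.2)
Conditions: Bu4NF, AcOH, THF, 0 °C to rt
Reagents that add atoms: none
Why: Fluoride-induced cleavage of the aryl silyl ether; buffering with acetic acid protonates the phenoxide as it forms, so the benzylic ether next to the 4-hydroxyaryl ring should not open and the four stereocentres stay untouched.

**Compound list**

1 | syringaldehyde (4-hydroxy-3,5-dimethoxybenzaldehyde) | COc1cc(C=O)cc(OC)c1O | starting material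
2 | 3,5-dimethoxy-4-[(triisopropylsilyl)oxy]benzaldehyde | COc1cc(C=O)cc(OC)c1O[Si](C(C)C)(C(C)C)C(C)C | intermediate
3 | (E)-crotylboronic acid pinacol ester, 2-[(2E)-but-2-en-1-yl]-4,4,5,5-tetramethyl-1,3,2-dioxaborolane | C/C=C/CB1OC(C)(C)C(C)(C)O1 | starting material
4 | pinacol borate ester of 5, 2-{[(1S,2S)-1-aryl-2-methylbut-3-en-1-yl]oxy}-4,4,5,5-tetramethyl-1,3,2-dioxaborolane | CC1(C)OB(O[C@H](c2cc(OC)c(O[Si](C(C)C)(C(C)C)C(C)C)c(OC)c2)[C@@H](C)C=C)OC1(C)C | intermediate
5 | (1S,2S)-1-{3,5-dimethoxy-4-[(triisopropylsilyl)oxy]phenyl}-2-methylbut-3-en-1-ol | O[C@H](c1cc(OC)c(O[Si](C(C)C)(C(C)C)C(C)C)c(OC)c1)[C@@H](C)C=C | intermediate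
6 | (3,4-dimethoxyphenyl)methanol | COc1ccc(CO)cc1OC | starting material
7 | 3,4-dimethoxybenzyl phenyl sulfide | COc1ccc(CSc2ccccc2)cc1OC | intermediate
8 | chloro(3,4-dimethoxyphenyl)methyl phenyl sulfide (racemic) | COc1ccc(C(Cl)Sc2ccccc2)cc1OC | intermediate
9 | sodium (1S,2S)-1-{3,5-dimethoxy-4-[(triisopropylsilyl)oxy]phenyl}-2-methylbut-3-en-1-olate | [Na+].[O-][C@H](c1cc(OC)c(O[Si](C(C)C)(C(C)C)C(C)C)c(OC)c1)[C@@H](C)C=C | intermediate
10 | (3,4-dimethoxyphenyl)(phenylsulfanyl)methyl (1S,2S)-1-{3,5-dimethoxy-4-[(triisopropylsilyl)oxy]phenyl}-2-methylbut-3-en-1-yl ether (both epimers at the acetal carbon) | COc1ccc(C(Sc2ccccc2)O[C@H](c3cc(OC)c(O[Si](C(C)C)(C(C)C)C(C)C)c(OC)c3)[C@@H](C)C=C)cc1OC | intermediate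
11 | (2R,3S,4S,5S)-2-(3,4-dimethoxyphenyl)-5-{3,5-dimethoxy-4-[(triisopropylsilyl)oxy]phenyl}-3,4-dimethyloxolane | COc1ccc([C@@H]2O[C@H](c3cc(OC)c(O[Si](C(C)C)(C(C)C)C(C)C)c(OC)c3)[C@@H](C)[C@@H]2C)cc1OC | intermediate
12 | 4-[(2S,3S,4S,5R)-5-(3,4-dimethoxyphenyl)-3,4-dimethyloxolan-2-yl]-2,6-dimethoxyphenol | COc1ccc([C@@H]2O[C@H](c3cc(OC)c(O)c(OC)c3)[C@@H](C)[C@@H]2C)cc1OC | target

**Count**

Total steps: 6. Longest linear sequence: 5 steps (steps 1, 2, 4, 5, 6); step 3 is a one-step side branch.

**Steps most likely to fail**

Step 5. What may go wrong: poor facial discrimination at C2 (the aryl group ending trans to the C3 methyl), reduction of the radical before ring closure, or beta-scission of the C5–O1 bond.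

Step 4. What may go wrong: slow O-alkylation of the hindered secondary alkoxide, so that chloride 8 is lost to hydrolysis or self-condensation before it is captured. The fallback sets out from 5 and comes back at 10. 3,4-Dimethoxybenzaldehyde and PhSH (BF3·OEt2, CH2Cl2) give the stable veratraldehyde bis(phenylsulfanyl)acetal F1. With free alcohol 5, N-iodosuccinimide and 2,6-di-tert-butyl-4-methylpyridine (4 Å sieves, CH2Cl2, −40 °C), one phenylthio group is removed by the soft electrophile and the thionium ion is captured by 5 to give 10. This is the thiophilic activation used for thioglycosides; it needs neither the alkoxide nor the chloride.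

Step 2. What may go wrong: poor enantiofacial discrimination or slow turnover with the electron-rich, 3,4,5-trioxygenated aldehyde under Brønsted acid catalysis. The fallback sets out from 2 and comes back at 5. It is a carbonyl crotylation by transfer hydrogenation: [Ir(cod)Cl]2, SEGPHOS (the antipode that gives the 1S,2S series), 4-cyano-3-nitrobenzoic acid, Cs2CO3, but-3-en-2-yl acetate, i-PrOH, THF, 60 °C. The nucleophile is a chiral crotyliridium complex formed in the catalytic cycle, so stereocontrol comes from the metal–ligand sphere and not from hydrogen bonding to a boronate. No compound outside the list is made (F0).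

Further compounds
F1 | step 4 | 3,4-dimethoxybenzaldehyde bis(phenylsulfanyl)acetal | COc1ccc(C(Sc2ccccc2)Sc2ccccc2)cc1OC
F0 | step 2 | none | none
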